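**Remark on the chemistry.** The carbon that carries the aryloxy group in 10, 11 and 13–17 is a stereocentre that the target does not retain. These compounds are planned as racemates (16 and 17 as diastereomer mixtures) and no stereocontrol is attempted.

Atom labels used throughout: ring A is C1 (ether oxygen), C2 (Br), C3 (Br), C4 (H), C5 (Br), C6 (OMe). Ring B is C1' (ether oxygen), C2' (H), C3' (Br), C4' (H), C5' (Br), C6' (OH).

## Analysis of the target

Target 20 is a pentabrominated diaryl ether without any stereocentre. Ring A is a 2,3,5-tribromo-6-methoxyphenyl unit bound through its C1 oxygen to C1' of ring B, and ring B is a phenol (C6'–OH) with bromine at C3' and C5'. The five aryl bromides rule out zerovalent palladium or nickel, hydrogenolysis, halogen–metal exchange and lithium amide or alkyllithium bases; C4–H of ring A lies between two bromines and is acidic enough to start bromine migration. The first difficulty is the central C1–O–C1' bond: on the ring A side it is flanked by OMe and Br, so the ring A phenoxide is di-ortho-substituted, electron-poor and a weak partner for any O-arylation. The second is the halogen pattern of ring A, which carries bromine ortho to the ether oxygen (C2) but none para to it (C4), so it cannot be installed by brominating a preformed diaryl ether. Ring B, in contrast, has exactly the pattern that bromination of a free 2-aryloxyphenol gives, C5' ortho and C3' para to the C6' hydroxyl. The strategy rests on this: ring B (C1'–C6') is carried as a cyclohexenone with C6' as the carbonyl and C1' as an sp3 carbon bound to the ring A oxygen. The ether bond can then be made by substitution at saturated carbon, the ring closed across C3'=C4', and aromatization and bromination left to the end.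

## Retrosynthetic reasoning

**20 ⇒ 18.** The C3'–Br and C5'–Br bonds are cut first. They lie para and ortho to the C6' hydroxyl and the other ortho position (C1') holds the ether oxygen, so a forward double electrophilic bromination of 18 has only these two sites. Ring A, with three bromines and its one C–H wedged between two of them, is inert by comparison. The gain is that ring B can be built free of halogen.

**18 ⇒ 15.** Ring B is taken back by one unsaturation to cyclohexenone 15, with C6' as carbonyl, C1' as the sp3 carbon bearing the ring A oxygen and C3'=C4' as the only ring alkene. A diaryl ether becomes an alkyl aryl ether and a benzene ring becomes a carbocycle that a ring closure can form. The forward reaction has to halogenate C3'=C4' and dehydrohalogenate twice; the resulting dienone is the keto tautomer of 18.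

**15 ⇒ 14.** The C3'=C4' bond is cut by ring-closing metathesis. It is the only C=C of the ring and lies remote from the carbonyl and the ether carbon. Cutting it gives the acyclic dienone 14, whose two alkenes are terminal and belong to two allyl groups. The forward step must close the six-membered ring with loss of the two terminal methylene carbons and leave the aryl bromides and the allyl ketone untouched.

**14 ⇒ 11 + 12.** The C5'–C6' bond is cut between the carbonyl and its allyl group. The N-methoxy-N-methylamide 11 is chosen as acyl partner because its chelated adduct with allylmagnesium bromide 12 stops at the ketone.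

**11 ⇒ 10 ⇒ 9 ⇒ 7 + 8.** Amide 11 comes from ester 10, and 10 from malonate 9 by loss of one ethoxycarbonyl group. In 9 the C1'–C2' bond is cut to allyl bromide 8 and aryloxymalonate 7. The second ester is there only to acidify C1'–H, so that this C–C bond is made with a hydride base. An ordinary ester enolate would need a lithium amide, which ring A with its acidic C4–H would not tolerate.

**7 ⇒ 5 + 6.** The O–C1' bond is cut, the central disconnection of the ether. In the forward sense the phenoxide of 5 displaces bromide from bromomalonate 6 at an sp3 carbon activated by two carbonyls, which even a hindered, weakly nucleophilic phenoxide can do. No aryl–oxygen coupling is needed.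

**5 ⇒ 4 ⇒ 2 ⇒ 1.** The C2–Br bond of 5 is cut ortho to the hydroxyl to give 4. The C1–O bond of 4 is traced to the formyl group of 2 (aryl migration in a Baeyer–Villiger oxidation), and the methyl ether of 2 to the phenol of 1. Aldehyde 1 already carries the bromines at C3 and C5 in the right relation to the C6 oxygen.

## Alternatives that were turned down

**Alternative 1:**
- **Disconnection.** The four C–Br bonds ortho and para to the two oxygens (C3 and C5 on ring A, C3' and C5' on ring B) are cut together, which uncovers the symmetric 2,2'-oxydiphenol A1.
- **Forward key step.** Fourfold hydroxyl-directed bromination of A1 to bis(3,5-dibromo-2-hydroxyphenyl) ether A2, then mono-O-methylation to A3 and a fifth bromination at C2 of ring A.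
- **For.** The ether bond is bought ready-made, the key step is ordinary phenol chemistry, no ring is built, and three or four operations would suffice. On step count it is clearly stronger than the chosen route.
- **Against.** Neither step after the key step has a control element. The two hydroxyls of A2 are equivalent, so monomethylation to A3 is statistical. In A3 the fifth bromine must enter at C2 of ring A, ortho to the bridging oxygen and meta to the methoxy group. Ring B offers the exact counterpart, C2'–H, and as the ring of a free phenol it is the more easily attacked. Each ring also has a C–H para to the bridging oxygen.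
- **Comparison.** The chosen route is about three times as long, but every bromine of ring A is in place before the ether exists, and ring B is brominated when it is the only reactive ring.

**Alternative 2:**
- **Disconnection.** The C6'–O bond of ring B is cut and traced to a carbonyl bridge, so the diaryl ether comes from 4-methoxyxanthone A4.
- **Forward key step.** A peracid inserts oxygen between the carbonyl carbon and the unsubstituted aryl ring of A4 to give the seven-membered lactone A5. Hydrolysis would give hydroxy acid A6; its carboxyl group at C2 of ring A then has to be replaced by bromine and four more bromines added.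
- **For.** Both ether C–O bonds exist in a tricycle that is easy to make, the new oxygen lands exactly ortho to the ether on ring B, and no hindered O-arylation is needed. If every step worked, it would be shorter than the chosen route.
- **Against.** The xanthone carbonyl is a vinylogous ester, doubly conjugated with the ring oxygen, and adds peracids poorly. Both candidate migrating carbons carry an ortho ring oxygen, so nothing in the structure makes the unsubstituted ring migrate in preference to the methoxy ring. Afterwards a bromodecarboxylation at C2 and a bromination of ring A are needed, in which the methoxy group (directing to C3 and C5) must beat the ether oxygen (directing to C4).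
- **Comparison.** The chosen route has more steps, but each bond is made by a reaction whose site is fixed by the substrate. Alternative 2 puts two uncontrolled selectivities in series.

**Alternative 3:**
- **Disconnection.** Ring B is cut at C1'–C2' and C5'–C6' into 3,5-dibromo-2-pyrone A7 and the bis(trimethylsilyl) ketene acetal A8, which carries ring A on oxygen.
- **Forward key step.** A8 adds across C6 and C3 of A7. The bicyclic lactone adduct extrudes its carboxyl bridge and eliminates one silyloxy group to give the trimethylsilyl ether A9 of target 20.
- **For.** Ring B arrives with both bromines and both oxygens in place, the polarity of the two partners fixes the regiochemistry, the only aromatizing elimination open to the adduct is the desired one, and the ether bond is again made at sp3 carbon from phenol 5. It is more convergent and several steps shorter than the chosen route, and on these points it is the stronger plan.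
- **Against.** A8 must be made from 5 by O-alkylation with a haloacetate and then double enolization and silylation with a strong amide base, which is the very reagent that the acidic C4–H of ring A forbids. A8 is moisture-sensitive, and its reacting carbon carries a di-ortho-substituted aryloxy group and must bond to C6 of A7 in a congested transition state. A stepwise conjugate addition with opening of the pyrone ring is a plausible competitor to cycloaddition.
- **Comparison.** The chosen route gives up convergence for ordinary reagents: carbonate and hydride bases, a cold Grignard addition and a ring-closing metathesis of two terminal alkenes, with the ring B bromines placed last by the hydroxyl group.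

Key step: step 9

## Route

Step 1
Reactants: 1 3,5-dibromo-2-hydroxybenzaldehyde (3,5-dibromosalicylaldehyde)
Product: 2 3,5-dibromo-2-methoxybenzaldehyde
Conditions: MeI, K2CO3, DMF, rt
Reagents that add atoms: iodomethane, CI
Why: Williamson ether synthesis; the phenol, acidified by two bromines and the ortho formyl group, is ionized by K2CO3 and the phenoxide displaces iodide from iodomethane, there being no other nucleophilic site.

Step 2
Reactants: 2 3,5-dibromo-2-methoxybenzaldehyde
Product: 4 3,5-dibromo-2-methoxyphenol, via aryl formate 3 (not isolated)
Conditions: mCPBA, CH2Cl2, 40 °C; then K2CO3 (cat.), MeOH, rt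
Reagents that add atoms: meta-chloroperoxybenzoic acid (mCPBA), OOC(=O)c1cccc(Cl)c1
Why: Baeyer–Villiger (Dakin-type) oxidation of an ortho-alkoxybenzaldehyde; in the peracid adduct the aryl group, supported by the ortho methoxy lone pair, migrates to oxygen, and formate 3 is transesterified by methanol to the phenol in the same flask.

Step 3
Reactants: 4 3,5-dibromo-2-methoxyphenol
Product: 5 2,3,5-tribromo-6-methoxyphenol
Conditions: NBS (1.0 equiv), iPr2NH (10 mol%), CH2Cl2, 0 °C → rt
Reagents that add atoms: N-bromosuccinimide (NBS), O=C1CCC(=O)N1Br
Why: Amine-catalysed ortho-bromination of a phenol (electrophilic aromatic substitution); the N-bromoamine formed in the flask is hydrogen-bonded to the hydroxyl and delivers bromine to the one free ortho carbon. The para C–H is wedged between two bromines and the methoxy group has no free ortho or para position, so only the hydroxyl directs.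

Step 4
Reactants: 5 2,3,5-tribromo-6-methoxyphenol; 6 diethyl 2-bromopropanedioate (diethyl bromomalonate)
Product: 7 diethyl 2-(2,3,5-tribromo-6-methoxyphenoxy)propanedioate
Conditions: K2CO3, DMF, rt → 50 °C
Reagents that add atoms: none
Why: O-alkylation of a phenoxide by SN2 displacement at a carbon activated by two ester carbonyls; the acidic tribromophenol is fully ionized by K2CO3. Making the ether at sp3 carbon avoids any O-arylation of this di-ortho-substituted, weakly nucleophilic phenoxide.

Step 5
Reactants: 7 diethyl 2-(2,3,5-tribromo-6-methoxyphenoxy)propanedioate; 8 3-bromoprop-1-ene (allyl bromide)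
Product: 9 diethyl 2-(prop-2-en-1-yl)-2-(2,3,5-tribromo-6-methoxyphenoxy)propanedioate
Conditions: NaH, THF–DMF, 0 °C; then 8, rt
Reagents that add atoms: none
Why: Malonic ester alkylation; the doubly activated C–H of 7 is removed by NaH and the soft enolate attacks allyl bromide at carbon (SN2). NaH does not touch aryl bromides or the ring A C–H.

Step 6
Reactants: 9 diethyl 2-(prop-2-en-1-yl)-2-(2,3,5-tribromo-6-methoxyphenoxy)propanedioate
Product: 10 ethyl 2-(2,3,5-tribromo-6-methoxyphenoxy)pent-4-enoate (racemic)
Conditions: LiCl, H2O, DMSO, 150 °C
Reagents that add atoms: none
Why: Krapcho dealkoxycarbonylation; chloride dealkylates one ethyl ester, the carboxylate loses carbon dioxide, and the α-aryloxy ester enolate is protonated by water. The conditions are neutral and relieve the congestion at the quaternary carbon.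

Step 7
Reactants: 10 ethyl 2-(2,3,5-tribromo-6-methoxyphenoxy)pent-4-enoate (racemic)
Product: 11 N-methoxy-N-methyl-2-(2,3,5-tribromo-6-methoxyphenoxy)pent-4-enamide (racemic)
Conditions: MeNHOMe·HCl, AlMe3, CH2Cl2, 0 → 40 °C; aq. HCl work-up
Reagents that add atoms: N,O-dimethylhydroxylamine hydrochloride, CNOC.Cl
Why: Weinreb aminolysis of an ester by the aluminium amide formed from AlMe3 and the amine salt. The aluminium reagent is chosen over a magnesium amide because it does not exchange with aryl bromides.

Step 8
Reactants: 11 N-methoxy-N-methyl-2-(2,3,5-tribromo-6-methoxyphenoxy)pent-4-enamide (racemic); 12 allylmagnesium bromide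
Product: 14 5-(2,3,5-tribromo-6-methoxyphenoxy)octa-1,7-dien-4-one (racemic), via magnesium hemiaminal chelate 13 (not isolated)
Conditions: THF, −78 °C; 1 M HCl, −78 → 0 °C
Reagents that add atoms: none
Why: Weinreb ketone synthesis; the N-methoxy group holds the tetrahedral adduct 13 as a five-membered magnesium chelate, so the ketone appears only on quenching and cannot add a second allyl group. Carbonyl addition of the allyl Grignard reagent through its cyclic transition state is far faster at −78 °C than bromine–magnesium exchange, and the cold acidic quench avoids base-induced migration of the new double bond into conjugation.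

Step 9
Reactants: 14 5-(2,3,5-tribromo-6-methoxyphenoxy)octa-1,7-dien-4-one (racemic)
Product: 15 2-(2,3,5-tribromo-6-methoxyphenoxy)cyclohex-4-en-1-one (racemic)
Conditions: second-generation Grubbs catalyst (H2IMes)(PCy3)Cl2Ru=CHPh (3 mol%), 1,4-benzoquinone (10 mol%), CH2Cl2 (0.01 M), 40 °C
Reagents that add atoms: none
Why: Ring-closing olefin metathesis: the ruthenium benzylidene exchanges with one terminal alkene of 14, the new alkylidene adds to the other terminal alkene by [2+2] cycloaddition, and cycloreversion of the ruthenacyclobutane releases 15 and a ruthenium methylidene that turns over with loss of ethene. The closest known reaction type is the ring-closing metathesis of octa-1,7-dien-4-ones and other 1,7-dienes to cyclohex-3-enones and cyclohexenes with this catalyst class. One ring closes, the six-membered carbocycle that becomes ring B, by joining C2 and C7 of the chain (the C3'=C4' bond) through a ruthenacyclobutane fused to the nascent ring; a 1,7-diene gives the least strained ring size and escape of ethene makes the closure irreversible. No stereocentre is formed, and the aryloxy-bearing carbon stays racemic until it is flattened in step 10. The step needs chemoselectivity for ring closure over migration of the allyl-ketone double bond into conjugation, over intermolecular metathesis and over any reaction at the three aryl bromides. Both alkenes are terminal and monosubstituted, so loading and closure are fast; high dilution favours the ring, 1,4-benzoquinone intercepts the ruthenium hydrides that cause migration, and ruthenium alkylidenes do not insert into aryl C–Br bonds. Chelation of the alkylidene by the ketone or ether oxygen is possible only through small rings that open at 40 °C, and 15 is passed through a short silica pad and used at once so that its double bond stays out of conjugation.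

Step 10
Reactants: 15 2-(2,3,5-tribromo-6-methoxyphenoxy)cyclohex-4-en-1-one (racemic)
Product: 18 2-(2,3,5-tribromo-6-methoxyphenoxy)phenol, via dibromoketone 16 (not isolated), via bromoenone 17 (not isolated)
Conditions: Br2 (1.05 equiv), CH2Cl2, −78 °C; then DBU (3 equiv), −78 °C → rt
Reagents that add atoms: bromine, BrBr (its atoms are carried by 16 and 17 only and are lost again before 18)
Why: Bromination–dehydrobromination aromatization of a cyclohexenone; anti addition of bromine to the isolated alkene at −78 °C outruns enol bromination and gives 16. DBU removes the β-bromide by E1cB elimination to give γ-bromoenone 17, and E2 loss of the allylic bromide gives the 2,4-dienone, which tautomerizes to phenol 18.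

Step 11
Reactants: 18 2-(2,3,5-tribromo-6-methoxyphenoxy)phenol
Product: 20 2,4-dibromo-6-(2,3,5-tribromo-6-methoxyphenoxy)phenol (target), via para-bromophenol 19 (not isolated)
Conditions: Br2 (2.05 equiv), NaOAc, AcOH, rt; aq. Na2S2O3 work-up
Reagents that add atoms: bromine, BrBr
Why: Electrophilic aromatic bromination directed by the free C6' hydroxyl, first para (C3') and then at the only free ortho carbon (C5'), the other ortho carbon carrying the ether oxygen. Ring A is deactivated by three bromines and its single C–H is shielded by two of them, so two equivalents stop at the target.

## Compound list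

1 | 3,5-dibromo-2-hydroxybenzaldehyde | O=Cc1cc(Br)cc(Br)c1O | starting material
2 | 3,5-dibromo-2-methoxybenzaldehyde | COc1c(Br)cc(Br)cc1C=O | intermediate
3 | 3,5-dibromo-2-methoxyphenyl formate | COc1c(Br)cc(Br)cc1OC=O | intermediate (not isolated)
4 | 3,5-dibromo-2-methoxyphenol | COc1c(O)cc(Br)cc1Br | intermediate
5 | 2,3,5-tribromo-6-methoxyphenol | COc1c(O)c(Br)c(Br)cc1Br | intermediate
6 | diethyl 2-bromopropanedioate | CCOC(=O)C(Br)C(=O)OCC | starting material
7 | diethyl 2-(2,3,5-tribromo-6-methoxyphenoxy)propanedioate | CCOC(=O)C(Oc1c(OC)c(Br)cc(Br)c1Br)C(=O)OCC | intermediate
8 | 3-bromoprop-1-ene | C=CCBr | starting material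
9 | diethyl 2-(prop-2-en-1-yl)-2-(2,3,5-tribromo-6-methoxyphenoxy)propanedioate | CCOC(=O)C(CC=C)(Oc1c(OC)c(Br)cc(Br)c1Br)C(=O)OCC | intermediate
10 | ethyl 2-(2,3,5-tribromo-6-methoxyphenoxy)pent-4-enoate (racemic) | CCOC(=O)C(CC=C)Oc1c(OC)c(Br)cc(Br)c1Br | intermediate
11 | N-methoxy-N-methyl-2-(2,3,5-tribromo-6-methoxyphenoxy)pent-4-enamide (racemic) | CON(C)C(=O)C(CC=C)Oc1c(OC)c(Br)cc(Br)c1Br | intermediate
12 | allylmagnesium bromide | C=CC[Mg]Br | starting material
13 | bromomagnesium 4-[methoxy(methyl)amino]-5-(2,3,5-tribromo-6-methoxyphenoxy)octa-1,7-dien-4-olate (chelate, diastereomer mixture) | C=CCC(O[Mg]Br)(N(C)OC)C(CC=C)Oc1c(OC)c(Br)cc(Br)c1Br | intermediate (not isolated)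
14 | 5-(2,3,5-tribromo-6-methoxyphenoxy)octa-1,7-dien-4-one (racemic) | C=CCC(=O)C(CC=C)Oc1c(OC)c(Br)cc(Br)c1Br | intermediate
15 | 2-(2,3,5-tribromo-6-methoxyphenoxy)cyclohex-4-en-1-one (racemic) | O=C1CC=CCC1Oc1c(OC)c(Br)cc(Br)c1Br | intermediate
16 | trans-4,5-dibromo-2-(2,3,5-tribromo-6-methoxyphenoxy)cyclohexan-1-one (racemic, both C2 epimers) | O=C1CC(Br)C(Br)CC1Oc1c(OC)c(Br)cc(Br)c1Br | intermediate (not isolated)
17 | 4-bromo-6-(2,3,5-tribromo-6-methoxyphenoxy)cyclohex-2-en-1-one (racemic, diastereomer mixture) | O=C1C=CC(Br)CC1Oc1c(OC)c(Br)cc(Br)c1Br | intermediate (not isolated)
18 | 2-(2,3,5-tribromo-6-methoxyphenoxy)phenol | Oc1ccccc1Oc1c(OC)c(Br)cc(Br)c1Br | intermediate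
19 | 4-bromo-2-(2,3,5-tribromo-6-methoxyphenoxy)phenol | Oc1ccc(Br)cc1Oc1c(OC)c(Br)cc(Br)c1Br | intermediate (not isolated)
20 | 2,4-dibromo-6-(2,3,5-tribromo-6-methoxyphenoxy)phenol | COc1c(Br)cc(Br)c(Br)c1Oc1cc(Br)cc(Br)c1O | target

## Step count and least certain steps

Total: 11 steps. Longest linear sequence: 11 steps from 1 (the route is linear; 6, 8 and 12 are bought).

**Step 9 (key step).** The most likely failure is migration of the allyl-ketone double bond of 14 into conjugation before the ring closes, through ruthenium hydrides or traces of base. Metathesis of the migrated diene would then close a five-membered ring, or the conjugated enone would stop reacting; chelation of the alkylidene by the carbonyl can also slow turnover. The fallback sets out from 14 and removes the ketone before the metathesis. Reduction with NaBH4 in MeOH at 0 °C should give the dienol 5-(2,3,5-tribromo-6-methoxyphenoxy)octa-1,7-dien-4-ol F1 as a diastereomer mixture, in which no conjugation can pull the alkene. Ring-closing metathesis with the same ruthenium catalyst should give 6-(2,3,5-tribromo-6-methoxyphenoxy)cyclohex-3-en-1-ol F2, and oxidation with Dess–Martin periodinane buffered with NaHCO3 comes back to the route at 15.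

**Step 10.** After the first dehydrobromination, enolization toward the aryloxy-bearing carbon can compete with the second elimination and lead to intramolecular displacement of the allylic bromide (three-membered ring formation). If 15 has slipped into conjugation beforehand, bromine addition also gives a dibromide that cannot aromatize. The fallback sets out from 15 and uses dehydrogenation instead of halogenation. Silylation with tBuMe2SiOSO2CF3 and Et3N should give the dienol ether tert-butyl(dimethyl){[6-(2,3,5-tribromo-6-methoxyphenoxy)cyclohexa-1,3-dien-1-yl]oxy}silane F3. DDQ in benzene at rt should abstract hydride and give the aryl silyl ether tert-butyl(dimethyl)[2-(2,3,5-tribromo-6-methoxyphenoxy)phenoxy]silane F4, and Bu4NF comes back to the route at 18.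

**Step 3.** Site selectivity may be poor: attack para to the hydroxyl, between the two bromines, or a second bromination can compete, because para attack is electronically as good as ortho attack and only sterics and the amine-directed delivery disfavour it. The fallback sets out from 4 and fixes the site by chelation. Acylation with Me2NCOCl and K2CO3 should give 3,5-dibromo-2-methoxyphenyl N,N-dimethylcarbamate F5. Carbamate-directed ortho C–H bromination with Pd(OAc)2 (cat.), NBS and TsOH in 1,2-dichloroethane can reach only the one ortho C–H and should give 2,3,5-tribromo-6-methoxyphenyl N,N-dimethylcarbamate F6. Hydrolysis with KOH in hot ethanol comes back to the route at 5.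

**Step 4.** The hindered phenoxide may attack the bromine of 6 instead of its carbon (bromine transfer, which leads to ring bromination and reduced malonate), or substitute too slowly. The fallback sets out from 5 and reverses the polarity of the ether formation. A Mitsunobu reaction (PPh3, diisopropyl azodicarboxylate, THF, 0 °C → rt) with commercial racemic ethyl 2-hydroxypent-4-enoate (CCOC(=O)C(O)CC=C) uses the acidic phenol as the nucleophile and comes back to the route at 10, leaving out 7 and 9.

**Step 8.** The allyl ketone may isomerize to the conjugated enone during addition or work-up, or the Grignard reagent may enolize the α-aryloxy amide instead of adding. The fallback sets out from 10 and avoids a basic organometal. Reduction with iBu2AlH in CH2Cl2 at −78 °C should give the aldehyde 2-(2,3,5-tribromo-6-methoxyphenoxy)pent-4-enal F7. Allylation with allylboronic acid pinacol ester in CH2Cl2 at rt should give the dienol 5-(2,3,5-tribromo-6-methoxyphenoxy)octa-1,7-dien-4-ol F1, the same compound as in the fallback for step 9. Oxidation with Dess–Martin periodinane and NaHCO3 comes back to the route at 14; F1 can also be carried on through F2 to 15.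

## Further compounds

F1 | step 9 | 5-(2,3,5-tribromo-6-methoxyphenoxy)octa-1,7-dien-4-ol (racemic, diastereomer mixture) | C=CCC(O)C(CC=C)Oc1c(OC)c(Br)cc(Br)c1Br
F2 | step 9 | 6-(2,3,5-tribromo-6-methoxyphenoxy)cyclohex-3-en-1-ol (racemic, diastereomer mixture) | OC1CC=CCC1Oc1c(OC)c(Br)cc(Br)c1Br
F3 | step 10 | tert-butyl(dimethyl){[6-(2,3,5-tribromo-6-methoxyphenoxy)cyclohexa-1,3-dien-1-yl]oxy}silane (racemic) | CC(C)(C)[Si](C)(C)OC1=CC=CCC1Oc1c(OC)c(Br)cc(Br)c1Br
F4 | step 10 | tert-butyl(dimethyl)[2-(2,3,5-tribromo-6-methoxyphenoxy)phenoxy]silane | CC(C)(C)[Si](C)(C)Oc1ccccc1Oc1c(OC)c(Br)cc(Br)c1Br
F5 | step 3 | 3,5-dibromo-2-methoxyphenyl N,N-dimethylcarbamate | COc1c(Br)cc(Br)cc1OC(=O)N(C)C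
F6 | step 3 | 2,3,5-tribromo-6-methoxyphenyl N,N-dimethylcarbamate | COc1c(OC(=O)N(C)C)c(Br)c(Br)cc1Br
F0 | step 4 | none | none
F7 | step 8 | 2-(2,3,5-tribromo-6-methoxyphenoxy)pent-4-enal (racemic) | C=CCC(C=O)Oc1c(OC)c(Br)cc(Br)c1Br
A1 | alternative 1 | 2,2'-oxydiphenol | Oc1ccccc1Oc1ccccc1O
A2 | alternative 1 | bis(3,5-dibromo-2-hydroxyphenyl) ether | Oc1c(Br)cc(Br)cc1Oc1cc(Br)cc(Br)c1O
A3 | alternative 1 | 2,4-dibromo-6-(3,5-dibromo-2-methoxyphenoxy)phenol | COc1c(Br)cc(Br)cc1Oc1cc(Br)cc(Br)c1O
A4 | alternative 2 | 4-methoxy-9H-xanthen-9-one | COc1cccc2c1Oc1ccccc1C2=O
A5 | alternative 2 | methoxy-substituted dibenzo[b,e][1,4]dioxepin-11-one (seven-membered lactone, methoxy group next to the ether oxygen on the acyl-bearing ring) | COc1cccc2c1Oc1ccccc1OC2=O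
A6 | alternative 2 | 2-(2-hydroxyphenoxy)-3-methoxybenzoic acid | COc1cccc(C(=O)O)c1Oc1ccccc1O
A7 | alternative 3 | 3,5-dibromo-2H-pyran-2-one | O=C1OC=C(Br)C=C1Br
A8 | alternative 3 | 1,1-bis(trimethylsilyloxy)-2-(2,3,5-tribromo-6-methoxyphenoxy)ethene | C[Si](C)(C)OC(O[Si](C)(C)C)=COc1c(OC)c(Br)cc(Br)c1Br
A9 | alternative 3 | [2,4-dibromo-6-(2,3,5-tribromo-6-methoxyphenoxy)phenoxy]trimethylsilane | COc1c(Br)cc(Br)c(Br)c1Oc1cc(Br)cc(Br)c1O[Si](C)(C)C
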